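**Plan**

- Retrosynthesis: reduce C5–OH back to a C5 ketone; cut the C1–C9 bond of the cyclobutane, which turns the bicyclo[7.2.0] core into an eleven-membered (humulane) ring with a radical precursor at C9; cut the dihydropyran (O–C8 and C13–C1′) by retro-hetero-Diels–Alder to an exocyclic-methylene carbinol, syncarpic acid and isovaleraldehyde; the macrocycle is zerumbone after a 1,3-carbonyl transposition.
- Forward: the eleven-membered ring (zerumbone) and the trione ring (syncarpic acid) are bought; the dihydropyran is made by cycloaddition (step 6); the cyclobutane is closed last (step 8) by a transannular C9→C1 radical addition, which leaves the nine-membered ring out of the eleven-membered one.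
- Enabling feature: C9–C10–C11–C1 already lie in a row in the macrocycle, so only the C1–C9 bond is missing. C11 carries the gem-dimethyl group inside the forming ring. C1 is the δ-terminus of a C1=C2–C3=C4–C5=O dienone whose carbonyl becomes the C5–OH. C9 sits next to the spiro carbon C8, where an allylic carbinol serves first as stereochemical relay and then as radical precursor.
- Stereochemistry: one catalytic step (Shi epoxidation) sets the C9 carbinol. It relays to C8 and C1′ in the cycloaddition and is then erased. C8 and the E-geometry of C1=C2 set C9 and C1 together in the ring closure. C5 comes from a CBS reduction, and the Z-C3=C4 alkene from the Wharton step and the ring.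

Key step: step 8

Numbering: atoms are numbered as in the caryophyllane part of the target (cyclobutane C1, C9, C10, C11; spiro carbon C8; C4 bears the methyl, C5 the hydroxyl; C13 is the pyran CH2, C1′ the isobutyl-bearing carbon).
Assumption: zerumbone and syncarpic acid are taken as catalogue compounds, and the peroxide anion is assumed to attack zerumbone at C5, the enone β-carbon that is not shielded by the gem-dimethyl group.

**Step 1**
Reactants: 1 zerumbone
Product: 2 rac-trans-4,5-epoxyzerumbone (epoxide on the methyl-bearing enone bond; positions 2,3 in zerumbone numbering)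
Conditions: t-BuOOH, DBU, CH2Cl2, 0 °C to rt
Reagents that add atoms: tert-butyl hydroperoxide, CC(C)(C)OO
Why: Weitz–Scheffer nucleophilic epoxidation, in which the peroxide anion should add to C5 (C1 is neopentylic) and the enolate closes the trans-epoxide; the racemate suffices because both new stereocentres are erased in steps 2 and 3.

**Step 2**
Reactants: 2 rac-trans-4,5-epoxyzerumbone
Product: 4 (±)-(2Z,4E,8E)-2,6,6,9-tetramethylcycloundeca-2,4,8-trien-1-ol, via epoxy hydrazone 3 (not isolated)
Conditions: N2H4·H2O, AcOH (cat.), MeOH, 0 °C to rt
Reagents that add atoms: none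
Why: Wharton transposition, in which the C3 hydrazone opens the epoxide to an alkenyl diazene that loses N2, moving the oxygen from C3 to C5 and leaving C3=C4 conjugated with the untouched E-C1=C2 bond; the Z geometry is the one expected from the s-trans arrangement of the ring enone and is not binding, since the later radical is delocalised over this bond.

**Step 3**
Reactants: 4 (±)-(2Z,4E,8E)-2,6,6,9-tetramethylcycloundeca-2,4,8-trien-1-ol
Product: 5 (2Z,4E,8E)-2,6,6,9-tetramethylcycloundeca-2,4,8-trien-1-one
Conditions: MnO2, CH2Cl2, rt
Reagents that add atoms: none
Why: Manganese dioxide oxidation of a dienylic alcohol gives the linear dienone in which C1 is the δ-terminus of the acceptor, the isolated C8=C9 alkene being inert to the oxidant.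

**Step 4**
Reactants: 5 (2Z,4E,8E)-2,6,6,9-tetramethylcycloundeca-2,4,8-trien-1-one
Product: 6 (2Z,4E,8R,9R)-8,9-epoxy-2,6,6,9-tetramethylcycloundeca-2,4-dien-1-one
Conditions: Shi ketone (D-fructose-derived, 30 mol%), Oxone, K2CO3, Bu4NHSO4, MeCN/DMM/aq. buffer (pH 10.5), 0 °C
Reagents that add atoms: Oxone (potassium peroxymonosulfate), [K+].[O-]S(=O)(=O)OO
Why: Shi asymmetric epoxidation, in which the chiral dioxirane should react only with the electron-rich, isolated E-trisubstituted C8=C9 alkene (the dienone double bonds are deactivated) and, by the spiro transition-state model for E-alkenes, give the (R,R)-epoxide that fixes the relay centre C9.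

**Step 5**
Reactants: 6 (2Z,4E,8R,9R)-8,9-epoxy-2,6,6,9-tetramethylcycloundeca-2,4-dien-1-one
Product: 8 (2Z,4E,8R)-8-hydroxy-2,6,6-trimethyl-9-methylidenecycloundeca-2,4-dien-1-one, via trimethylsilyl ether 7 (not isolated)
Conditions: TMSOTf, DBU, PhMe, −40 °C to rt; then 1 M HCl, THF, 0 °C
Reagents that add atoms: none
Why: Silyl triflate/amidine-mediated epoxide-to-allylic-alcohol isomerisation, in which the epoxide opens at the tertiary carbon C8 and the base removes a proton from the C8 methyl group (Hofmann-type), so the C9–O bond keeps its configuration and the exocyclic C8=C13 alkene appears; the remaining ring alkenes are deactivated by the ketone and should not intercept the cation.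

**Step 6**
Reactants: 8 (2Z,4E,8R)-8-hydroxy-2,6,6-trimethyl-9-methylidenecycloundeca-2,4-dien-1-one; 9 syncarpic acid; 10 isovaleraldehyde
Product: 12 spiro-dihydropyran cycloadduct with (8S,9R,1′R) configuration (macrocyclic dienone and C9 carbinol retained), via enetrione 11 (not isolated)
Conditions: ethylenediammonium diacetate (20 mol%), PhMe, 80 °C
Reagents that add atoms: none
Why: Domino Knoevenagel/inverse-electron-demand hetero-Diels–Alder reaction, in which the electron-poor oxadiene 11 should react only with the 1,1-disubstituted alkene (oxygen to C8, C1′ to C13); C8 should be set by the carbinol (C–O inside and hydrogen-bonded, attack anti to the ring branch C10) and C1′ by exo placement of the branched C9 arm, which puts isobutyl cis to C7.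

**Step 7**
Reactants: 12 spiro-dihydropyran cycloadduct
Product: 13 O-phenyl thionocarbonate of 12 at the C9 oxygen
Conditions: PhOC(S)Cl, DMAP, pyridine, CH2Cl2, rt
Reagents that add atoms: O-phenyl chlorothionoformate, S=C(Cl)Oc1ccccc1
Why: DMAP-catalysed acylation of the hindered secondary carbinol gives the Barton–McCombie radical precursor without strong base, so the enolisable dienone and the vinylogous ester stay untouched and no stereocentre changes.

**Step 8**
Reactants: 13 O-phenyl thionocarbonate of 12
Product: 14 5-oxo precursor of the target, (1R,8S,9S,1′R), with the trans-fused gem-dimethylcyclobutane and the Z-C3=C4 enone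
Conditions: (Me3Si)3SiH, AIBN (syringe pump), PhH (0.005 M), 80 °C
Reagents that add atoms: none
Why: Proposed new method: the silyl radical cleaves the thionocarbonate (Barton–McCombie initiation) to a secondary C9 radical that adds across the ring to C1, the δ-terminus of the C1=C2–C3=C4–C5=O dienone, and the oxygen-stabilised pentadienyl radical so formed takes hydrogen at its less hindered terminus C2 to give the conjugated Z-enone; the closest known reaction types are radical 4-exo-trig cyclisations onto unsaturated carbonyl acceptors that carry a gem-disubstituted tether, transannular radical cyclisations of macrocycles and radical 1,6-additions to dienones. The cyclobutane C1–C9–C10–C11 is closed in the 4-exo-trig mode and transannularly, so that the same bond leaves the nine-membered carbocycle out of the eleven-membered one; the gem-dimethyl group on C11 inside the forming ring (Thorpe–Ingold effect) and the strong stabilisation of the product radical should offset the ring strain and make re-opening slower than hydrogen transfer. C1 is controlled by the E-geometry of C1=C2, because C3, anti to C11, occupies the flank of the incipient four-membered ring on which C8 would have to lie for cis-fusion, so C8 and C2 should take opposite faces (trans-fusion). C9 is controlled by the spiro centre C8: the radical should close through the conformer that puts the CH2–CMe2 edge beside the small ether oxygen and the pyran methylene C13 beside H9, which is (1R,9S) from (8S). Regioselectivity is secured by topology, since bonding to C3 would trap the E-alkene in a six-membered ring and C2 and C4 are polarity-mismatched, and the carbinol stereocentre, having done its relay duty, is erased. Premature reduction of the C9 radical and β-scission of its C8–O bond are the competing paths, which is why a slow hydrogen donor is added by syringe pump at high dilution.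

**Step 9**
Reactants: 14 5-oxo precursor of the target
Product: 15 Tomentodione O
Conditions: (S)-Me-CBS (20 mol%), catecholborane, PhMe, −78 °C
Reagents that add atoms: none
Why: Corey–Bakshi–Shibata reduction, in which the oxazaborolidine treats the α-methylalkenyl arm as the large group and should give the (5R)-allylic alcohol under reagent control, while the vinylogous-ester carbonyl is deactivated and the ketone flanked by two quaternary carbons is too hindered to react.

**Compound list**

1 | zerumbone, (2E,6E,10E)-2,6,9,9-tetramethylcycloundeca-2,6,10-trien-1-one | O=C1/C(C)=C/CC/C(C)=C/CC(C)(C)/C=C/1 | starting material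
2 | rac-trans-4,5-epoxyzerumbone (one enantiomer drawn) | O=C1[C@]2(C)O[C@H]2CC/C(C)=C/CC(C)(C)/C=C/1 | intermediate
3 | C3 hydrazone of 2 (one enantiomer drawn) | NN=C1[C@]2(C)O[C@H]2CC/C(C)=C/CC(C)(C)/C=C/1 | intermediate (not isolated)
4 | (±)-(2Z,4E,8E)-2,6,6,9-tetramethylcycloundeca-2,4,8-trien-1-ol | OC1CC/C(C)=C/CC(C)(C)/C=C/C=C1/C | intermediate
5 | (2Z,4E,8E)-2,6,6,9-tetramethylcycloundeca-2,4,8-trien-1-one | O=C1CC/C(C)=C/CC(C)(C)/C=C/C=C1/C | intermediate
6 | (2Z,4E,8R,9R)-8,9-epoxy-2,6,6,9-tetramethylcycloundeca-2,4-dien-1-one | O=C1CC[C@@]2(C)O[C@@H]2CC(C)(C)/C=C/C=C1/C | intermediate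
7 | trimethylsilyl ether of 8 | O=C1CCC(=C)[C@H](O[Si](C)(C)C)CC(C)(C)/C=C/C=C1/C | intermediate (not isolated)
8 | (2Z,4E,8R)-8-hydroxy-2,6,6-trimethyl-9-methylidenecycloundeca-2,4-dien-1-one | O=C1CCC(=C)[C@H](O)CC(C)(C)/C=C/C=C1/C | intermediate
9 | syncarpic acid, 2,2,4,4-tetramethylcyclohexane-1,3,5-trione | CC1(C)C(=O)CC(=O)C(C)(C)C1=O | starting material
10 | isovaleraldehyde, 3-methylbutanal | CC(C)CC=O | starting material
11 | 2,2,4,4-tetramethyl-6-(3-methylbutylidene)cyclohexane-1,3,5-trione | CC(C)CC=C1C(=O)C(C)(C)C(=O)C(C)(C)C1=O | intermediate (not isolated)
12 | spiro-dihydropyran cycloadduct, (8S,9R,1′R), C9 carbinol, macrocyclic (Z,E)-dienone | O=C1CC[C@]2(C[C@@H](CC(C)C)C3=C(O2)C(C)(C)C(=O)C(C)(C)C3=O)[C@H](O)CC(C)(C)/C=C/C=C1/C | intermediate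
13 | O-phenyl thionocarbonate of 12 | O=C1CC[C@]2(C[C@@H](CC(C)C)C3=C(O2)C(C)(C)C(=O)C(C)(C)C3=O)[C@H](OC(=S)Oc4ccccc4)CC(C)(C)/C=C/C=C1/C | intermediate
14 | 5-oxo precursor of Tomentodione O, (1R,8S,9S,1′R), Z-enone | C/C1=C/C[C@@H]2[C@H](CC2(C)C)[C@]2(CCC1=O)C[C@@H](CC(C)C)C1=C(O2)C(C)(C)C(=O)C(C)(C)C1=O | intermediate
15 | Tomentodione O | C/C1=C/C[C@@H]2[C@H](CC2(C)C)[C@]2(CC[C@H]1O)C[C@@H](CC(C)C)C1=C(O2)C(C)(C)C(=O)C(C)(C)C1=O | target

**Step count and risks**

Total step count: 9. Longest linear sequence: 9 steps (1 to 15); 9 and 10 enter at step 6.

Step 8 (the step that carries the new-method label). What may go wrong: the C9 radical is reduced by the silane before the slow 4-exo closure, loses the enol-ether oxygen by β-scission of the C8–O bond, or closes through the wrong conformer (cis-fusion or the C9 epimer). The fallback uses known reaction types and sets out from 12. Dess–Martin oxidation gives the C9 ketone F1. Samarium diiodide (HMPA, t-BuOH, THF, −78 °C) then effects a reductive carbonyl–alkene cyclisation of the ketyl–olefin 4-exo-trig type between C9 and C1; whichever carbonyl is reduced first, the same bond results, and the product is the C9 cyclobutanol F2. Methyl chlorooxoacetate with DMAP gives the methyl oxalate F3. Tin hydride deoxygenation of this tertiary oxalate (Bu3SnH, AIBN, PhMe, 110 °C) replaces C9–O by C9–H, with the bulky spiro substituent expected to end trans to C2, and the route is rejoined at 14.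

Step 6. What may go wrong: the free carbinol adds to the enetrione (oxa-Michael) or is transposed under the weakly acidic conditions, and facial discrimination at the exocyclic alkene is insufficient, so that stereoisomeric cycloadducts dominate. The fallback changes the control element from a hydrogen-bonding carbinol to a bulky ether and sets out from 6. Isomerisation with TESOTf/DBU gives the triethylsilyl ether F4 directly. The cycloaddition with 9 and 10 is run on this ether (inside-alkoxy control, no free hydroxyl) to give the silyl ether cycloadduct F5. HF·pyridine then returns to 12.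

Step 5. What may go wrong: the Lewis-acid-activated epoxide rearranges by hydride shift to a ketone or is captured across the ring, or the elimination goes into the ring instead of to the methyl group.

**Further compounds**

F1 | step 8 | C9 ketone of 12 | O=C1CC[C@]2(C[C@@H](CC(C)C)C3=C(O2)C(C)(C)C(=O)C(C)(C)C3=O)C(=O)CC(C)(C)/C=C/C=C1/C
F2 | step 8 | C9 cyclobutanol (9-hydroxy analogue of 14; C9 configuration nominal, erased on deoxygenation) | C/C1=C/C[C@@H]2[C@](O)(CC2(C)C)[C@]2(CCC1=O)C[C@@H](CC(C)C)C1=C(O2)C(C)(C)C(=O)C(C)(C)C1=O
F3 | step 8 | methyl oxalate of F2 | C/C1=C/C[C@@H]2[C@](OC(=O)C(=O)OC)(CC2(C)C)[C@]2(CCC1=O)C[C@@H](CC(C)C)C1=C(O2)C(C)(C)C(=O)C(C)(C)C1=O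
F4 | step 6 | triethylsilyl ether of 8 | O=C1CCC(=C)[C@H](O[Si](CC)(CC)CC)CC(C)(C)/C=C/C=C1/C
F5 | step 6 | triethylsilyl ether of 12 | O=C1CC[C@]2(C[C@@H](CC(C)C)C3=C(O2)C(C)(C)C(=O)C(C)(C)C3=O)[C@H](O[Si](CC)(CC)CC)CC(C)(C)/C=C/C=C1/C
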